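**Retrosynthetic overview**

1. Last, the exocyclic methylene is put on C3 of the finished trans lactone acid (carboxylation, then decarboxylative Mannich methylenation); the chain ketone is held as a dioxolane for that operation only.
2. Before that, the only ring, the γ-lactone, is closed at the bond between the ring oxygen O1 and the chain-bearing carbon C5 by a carboxylate-directed, manganese-catalysed enantioselective C–H lactonization of an achiral open-chain keto acid (lactone numbering: O1, C2 carbonyl carbon, C3, C4 carboxyl-bearing carbon, C5).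
3. Enabling feature: C5 is the γ-carbon of the C2 carboxyl (C2–C3–C4–C5), so the carboxylate oxygen can reach a C5–H bond through a seven-membered hydrogen-transfer geometry. C4 bears a carboxyl and can therefore be carried as a malonate carbon with two identical esters, which leaves the precursor without a stereocenter and C5 with the only γ-hydrogens.
4. After ring closure one ester is removed and C4 is equilibrated, so both C4 epimers converge on the trans lactone.
5. The precursor comes from dimethyl malonate by two alkylations (16-bromohexadecan-2-one, made from 15-bromopentadecanoic acid, then tert-butyl bromoacetate); ring order: the lactone ring only, in step 5.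

Key step: step 5

Assumption: the sense of induction of the manganese catalyst on this substrate cannot be assigned in advance; the (S,S) ligand is written, and the (R,R) antipode is to be used if a trial run shows that (S,S) gives the (S) configuration at C5.

**Route**

Step 1
Reactants: 1 15-bromopentadecanoic acid
Product: 3 16-bromohexadecan-2-one, via 15-bromopentadecanoyl chloride 2 (not isolated)
Conditions: (COCl)2, cat. DMF, CH2Cl2, 0 °C to rt; then MeMgBr, Fe(acac)3 (3 mol%), THF, −78 °C
Reagents that add atoms: methylmagnesium bromide C[Mg]Br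
Why: Acid chloride formation followed by iron-catalysed acylation of the Grignard reagent, which at −78 °C should be much faster than attack on the primary bromide or over-addition to the ketone; no stereocenter is formed.

Step 2
Reactants: 3 16-bromohexadecan-2-one; 4 dimethyl malonate
Product: 5 dimethyl 2-(15-oxohexadecyl)propanedioate
Conditions: 4 (3 equiv), NaH (1.5 equiv), THF/DMF, 0 °C; then 3, NaI (10 mol%), 60 °C
Reagents that add atoms: none
Why: Malonic ester alkylation (SN2) with preformed sodium malonate in excess, which suppresses dialkylation and is too weakly basic to enolize the methyl ketone; no stereocenter is formed.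

Step 3
Reactants: 5 dimethyl 2-(15-oxohexadecyl)propanedioate; 6 tert-butyl bromoacetate
Product: 7 1-tert-butyl 2,2-dimethyl 17-oxooctadecane-1,2,2-tricarboxylate
Conditions: NaH (1.0 equiv), THF/DMF, 0 °C; then 6, rt
Reagents that add atoms: none
Why: Second malonic ester alkylation (SN2) with a reactive α-bromo ester builds the quaternary C4 with two identical ester groups, so no stereocenter arises, and one equivalent of base leaves the ketone un-enolized.

Step 4
Reactants: 7 1-tert-butyl 2,2-dimethyl 17-oxooctadecane-1,2,2-tricarboxylate
Product: 8 3,3-bis(methoxycarbonyl)-18-oxononadecanoic acid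
Conditions: CF3CO2H/CH2Cl2 (1:3), rt
Reagents that add atoms: none
Why: Acidolysis of the tert-butyl ester (E1 loss of isobutene) should free the one carboxyl that directs the next step while the methyl esters and the ketone stay intact.

Step 5
Reactants: 8 3,3-bis(methoxycarbonyl)-18-oxononadecanoic acid
Product: 9 dimethyl (2R)-5-oxo-2-(14-oxopentadecyl)dihydrofuran-3,3(2H)-dicarboxylate
Conditions: [Mn(OTf)2(L)] (2 mol%; L = (S,S)-TIPS-pdp, i.e. (2S,2'S)-1,1'-bis{[5-(triisopropylsilyl)pyridin-2-yl]methyl}-2,2'-bipyrrolidine), H2O2 (aq., 2 equiv, syringe pump), CF3CH2OH, 0 °C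
Reagents that add atoms: none
Why: Proposed new method: the free carboxylate of 8 binds the divalent manganese complex, H2O2 is cleaved heterolytically to a pentavalent oxomanganese carboxylate, this abstracts one of the two enantiotopic C5 hydrogens through a seven-membered 1,7-hydrogen-atom-transfer transition state, and the short-lived C5 radical is captured by the bound carboxylate oxygen (carboxylate rebound) before it can invert, so the O1–C5 bond and the ring form in one event (any hydroxyl-rebound leakage would cyclize to the same lactone with the same configuration). The closest known reaction type is the manganese-catalysed, carboxylic-acid-directed enantioselective γ-C–H lactonization of unactivated methylene groups with H2O2; new here is an acyclic substrate whose γ-CH2 lies next to a malonate quaternary carbon. The single ring closes as a five-membered lactone by intramolecular C–O bond formation at the γ-carbon within the coordination sphere of the metal. The only new stereocenter, C5, is controlled by the chiral ligand, which distinguishes the enantiotopic C5–H bonds; the substrate is achiral because C4 carries two identical esters. The step needs site selectivity against thirteen other chain methylenes and the ketone α-positions, and this is secured by the substrate: C5 holds the only γ-hydrogens, the quaternary C4 favours the reactive fold, and the oxidant is generated only on catalyst that carries the substrate as its carboxylate ligand. Over-oxidation should be held back because the remaining C5–H is deactivated by the acyloxy group.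

Step 6
Reactants: 9 dimethyl (2R)-5-oxo-2-(14-oxopentadecyl)dihydrofuran-3,3(2H)-dicarboxylate
Product: 11 methyl (2R,3S)-5-oxo-2-(14-oxopentadecyl)tetrahydrofuran-3-carboxylate, via cis methyl ester 10 (not isolated)
Conditions: LiCl, H2O, DMSO, 140 °C; then DBU (0.3 equiv), toluene, rt
Reagents that add atoms: none
Why: Krapcho dealkoxycarbonylation (chloride SN2 at a methyl ester, loss of CO2, protonation of the ester enolate) followed by amidine-mediated epimerization at C4 through the ester enolate should funnel both C4 epimers into the thermodynamically preferred trans isomer, while C5 is untouched because its C–O bond lies in the nodal plane of that enolate and β-elimination is not expected.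

Step 7
Reactants: 11 methyl (2R,3S)-5-oxo-2-(14-oxopentadecyl)tetrahydrofuran-3-carboxylate
Product: 12 (2R,3S)-5-oxo-2-(14-oxopentadecyl)tetrahydrofuran-3-carboxylic acid
Conditions: 6 M HCl, 1,4-dioxane, reflux
Reagents that add atoms: water O
Why: Acid-catalysed ester hydrolysis (acyl–oxygen cleavage) should not epimerize C4, and any ring-opened hydroxy acid recloses with retention at C5 because no alkyl–oxygen bond is broken.

Step 8
Reactants: 12 (2R,3S)-5-oxo-2-(14-oxopentadecyl)tetrahydrofuran-3-carboxylic acid
Product: 13 (2R,3S)-2-[13-(2-methyl-1,3-dioxolan-2-yl)tridecyl]-5-oxotetrahydrofuran-3-carboxylic acid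
Conditions: Me3SiOCH2CH2OSiMe3 (3 equiv), Me3SiOTf (5 mol%), CH2Cl2, −78 to −20 °C; aqueous work-up at pH 4
Reagents that add atoms: 1,2-bis(trimethylsilyloxy)ethane C[Si](C)(C)OCCO[Si](C)(C)C
Why: Noyori ketalization under aprotic conditions at low temperature should protect the methyl ketone without esterifying the free acid (a transient silyl ester is hydrolysed on work-up) or opening the lactone.

Step 9
Reactants: 13 (2R,3S)-2-[13-(2-methyl-1,3-dioxolan-2-yl)tridecyl]-5-oxotetrahydrofuran-3-carboxylic acid
Product: 15 (2R,3S)-4-methylidene-2-[13-(2-methyl-1,3-dioxolan-2-yl)tridecyl]-5-oxotetrahydrofuran-3-carboxylic acid, via lactone dicarboxylic acid 14 (not isolated)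
Conditions: MeOMgOCO2Me (2 M in DMF, excess), 130 °C; cold 1 M HCl work-up; then HCHO (37% aq.), PhNHMe, NaOAc, AcOH, rt
Reagents that add atoms: formaldehyde C=O
Why: Carboxylation of the lactone α-carbon C3 with methyl magnesium carbonate, driven by the magnesium chelate of the malonate-type half acid, followed by decarboxylative Mannich methylenation should install the exocyclic methylene, while the C4 carboxylate resists deprotonation and the dioxolane keeps the methyl ketone from being carboxylated.

Step 10
Reactants: 15 (2R,3S)-4-methylidene-2-[13-(2-methyl-1,3-dioxolan-2-yl)tridecyl]-5-oxotetrahydrofuran-3-carboxylic acid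
Product: 16 (2R,3S)-4-methylidene-5-oxo-2-(14-oxopentadecyl)tetrahydrofuran-3-carboxylic acid
Conditions: 1 M HCl, THF, rt
Reagents that add atoms: water O
Why: Acid-catalysed ketal hydrolysis under conditions mild enough to leave the α-methylene lactone and the trans C4/C5 stereocenters unchanged.

**Compound list**

1 | 15-bromopentadecanoic acid | OC(=O)CCCCCCCCCCCCCCBr | starting material
2 | 15-bromopentadecanoyl chloride | ClC(=O)CCCCCCCCCCCCCCBr | intermediate (not isolated)
3 | 16-bromohexadecan-2-one | CC(=O)CCCCCCCCCCCCCCBr | intermediate
4 | dimethyl malonate | COC(=O)CC(=O)OC | starting material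
5 | dimethyl 2-(15-oxohexadecyl)propanedioate | COC(=O)C(CCCCCCCCCCCCCCC(C)=O)C(=O)OC | intermediate
6 | tert-butyl bromoacetate | CC(C)(C)OC(=O)CBr | starting material
7 | 1-tert-butyl 2,2-dimethyl 17-oxooctadecane-1,2,2-tricarboxylate | CC(C)(C)OC(=O)CC(C(=O)OC)(C(=O)OC)CCCCCCCCCCCCCCC(C)=O | intermediate
8 | 3,3-bis(methoxycarbonyl)-18-oxononadecanoic acid | OC(=O)CC(C(=O)OC)(C(=O)OC)CCCCCCCCCCCCCCC(C)=O | intermediate
9 | dimethyl (2R)-5-oxo-2-(14-oxopentadecyl)dihydrofuran-3,3(2H)-dicarboxylate | O=C1O[C@H](CCCCCCCCCCCCCC(C)=O)C(C(=O)OC)(C(=O)OC)C1 | intermediate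
10 | methyl (2R,3R)-5-oxo-2-(14-oxopentadecyl)tetrahydrofuran-3-carboxylate (cis) | C1C(=O)O[C@H](CCCCCCCCCCCCCC(C)=O)[C@@H]1C(=O)OC | intermediate (not isolated)
11 | methyl (2R,3S)-5-oxo-2-(14-oxopentadecyl)tetrahydrofuran-3-carboxylate (trans) | C1C(=O)O[C@H](CCCCCCCCCCCCCC(C)=O)[C@H]1C(=O)OC | intermediate
12 | (2R,3S)-5-oxo-2-(14-oxopentadecyl)tetrahydrofuran-3-carboxylic acid | C1C(=O)O[C@H](CCCCCCCCCCCCCC(C)=O)[C@H]1C(=O)O | intermediate
13 | (2R,3S)-2-[13-(2-methyl-1,3-dioxolan-2-yl)tridecyl]-5-oxotetrahydrofuran-3-carboxylic acid | C1C(=O)O[C@H](CCCCCCCCCCCCCC2(C)OCCO2)[C@H]1C(=O)O | intermediate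
14 | (2R,3S)-2-[13-(2-methyl-1,3-dioxolan-2-yl)tridecyl]-5-oxotetrahydrofuran-3,4-dicarboxylic acid (C4 epimers) | OC(=O)C1C(=O)O[C@H](CCCCCCCCCCCCCC2(C)OCCO2)[C@H]1C(=O)O | intermediate (not isolated)
15 | (2R,3S)-4-methylidene-2-[13-(2-methyl-1,3-dioxolan-2-yl)tridecyl]-5-oxotetrahydrofuran-3-carboxylic acid | C=C1C(=O)O[C@H](CCCCCCCCCCCCCC2(C)OCCO2)[C@H]1C(=O)O | intermediate
16 | (2R,3S)-4-methylidene-5-oxo-2-(14-oxopentadecyl)tetrahydrofuran-3-carboxylic acid | C=C1C(=O)O[C@H](CCCCCCCCCCCCCC(C)=O)[C@H]1C(=O)O | target

**Count and risks**

Total step count: 10. Longest linear sequence: 10 steps (1 to 16); 4 and 6 are commercial building blocks.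

Steps most likely to fail:

1. Step 5 (proposed new method). Hydrogen abstraction at C5 may be slowed by the two ester groups on the neighbouring carbon, so that undirected oxidation of remote chain methylenes competes, and discrimination of the two enantiotopic hydrogens on a flexible chain may be incomplete. Fallback (sets out from 3, comes back at 12): the C5–O bond is made by carbonyl addition instead of C–H functionalization. Oxidation of the primary bromide of 3 with trimethylamine N-oxide in DMSO should give 15-oxohexadecanal F1. The succinate imide tert-butyl 4-[(4S)-4-benzyl-2-oxo-1,3-oxazolidin-3-yl]-4-oxobutanoate F2 is made from (S)-4-benzyl-1,3-oxazolidin-2-one (n-BuLi) and the pivaloyl mixed anhydride of mono-tert-butyl succinate. Its boron enolate (Bu2BOTf, iPr2NEt, CH2Cl2, −78 °C) should add to the aldehyde of F1 and not to the ketone in an Evans syn aldol reaction, giving tert-butyl (3S,4R)-3-{[(4S)-4-benzyl-2-oxo-1,3-oxazolidin-3-yl]carbonyl}-4-hydroxy-18-oxononadecanoate F3. CF3CO2H in CH2Cl2 should cleave the tert-butyl ester and close the lactone (a syn aldol gives the trans lactone) to (4S)-4-benzyl-3-{[(2R,3S)-5-oxo-2-(14-oxopentadecyl)tetrahydrofuran-3-yl]carbonyl}-1,3-oxazolidin-2-one F4. LiOH/H2O2 in THF/H2O at 0 °C should remove the auxiliary and give 12, from which steps 8 to 10 follow unchanged.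

2. Step 6. Equilibration at C4 may stop short of the trans isomer, or chloride at high temperature may open the lactone instead of dealkylating an ester. Fallback (sets out from 9, comes back at 11): hydrolytic instead of dealkylative removal of the extra carboxyl. 6 M HCl/AcOH at reflux should hydrolyse both methyl esters and decarboxylate the malonic acid to a mixture of 12 and its C3 epimer (2R,3R)-5-oxo-2-(14-oxopentadecyl)tetrahydrofuran-3-carboxylic acid F5. The mixture is esterified with Me3SiCHN2 in MeOH/toluene to 11 and 10, and equilibration with DBU in toluene should then give 11.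

3. Step 9. Carboxylation at C3 may be incomplete over the long reaction time at high temperature, the ketal may be lost prematurely, or the new double bond may migrate into the ring during work-up. Fallback (sets out from 13, comes back at 15): enolate aminomethylation instead of carboxylation. LiN(SiMe3)2 (2.3 equiv) in THF at −78 °C should give the carboxylate/lactone-enolate dianion, which is trapped with dimethyl(methylidene)ammonium iodide to give (2R,3S)-4-[(dimethylamino)methyl]-2-[13-(2-methyl-1,3-dioxolan-2-yl)tridecyl]-5-oxotetrahydrofuran-3-carboxylic acid F6. Quaternization with MeI should give [(4S,5R)-4-carboxy-5-[13-(2-methyl-1,3-dioxolan-2-yl)tridecyl]-2-oxotetrahydrofuran-3-yl]-N,N,N-trimethylmethanaminium iodide F7, and aqueous NaHCO3/EtOAc should eliminate trimethylamine to give 15.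

**Further compounds**

F1 | step 5 | 15-oxohexadecanal | O=CCCCCCCCCCCCCCC(C)=O
F2 | step 5 | tert-butyl 4-[(4S)-4-benzyl-2-oxo-1,3-oxazolidin-3-yl]-4-oxobutanoate | O=C(CCC(=O)OC(C)(C)C)N1[C@@H](Cc2ccccc2)COC1=O
F3 | step 5 | tert-butyl (3S,4R)-3-{[(4S)-4-benzyl-2-oxo-1,3-oxazolidin-3-yl]carbonyl}-4-hydroxy-18-oxononadecanoate | CC(C)(C)OC(=O)C[C@@H]([C@H](O)CCCCCCCCCCCCCC(C)=O)C(=O)N1[C@@H](Cc2ccccc2)COC1=O
F4 | step 5 | (4S)-4-benzyl-3-{[(2R,3S)-5-oxo-2-(14-oxopentadecyl)tetrahydrofuran-3-yl]carbonyl}-1,3-oxazolidin-2-one | C1C(=O)O[C@H](CCCCCCCCCCCCCC(C)=O)[C@H]1C(=O)N1[C@@H](Cc2ccccc2)COC1=O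
F5 | step 6 | (2R,3R)-5-oxo-2-(14-oxopentadecyl)tetrahydrofuran-3-carboxylic acid | C1C(=O)O[C@H](CCCCCCCCCCCCCC(C)=O)[C@@H]1C(=O)O
F6 | step 9 | (2R,3S)-4-[(dimethylamino)methyl]-2-[13-(2-methyl-1,3-dioxolan-2-yl)tridecyl]-5-oxotetrahydrofuran-3-carboxylic acid (C4 epimers) | CN(C)CC1C(=O)O[C@H](CCCCCCCCCCCCCC2(C)OCCO2)[C@H]1C(=O)O
F7 | step 9 | [(4S,5R)-4-carboxy-5-[13-(2-methyl-1,3-dioxolan-2-yl)tridecyl]-2-oxotetrahydrofuran-3-yl]-N,N,N-trimethylmethanaminium iodide | C[N+](C)(C)CC1C(=O)O[C@H](CCCCCCCCCCCCCC2(C)OCCO2)[C@H]1C(=O)O.[I-]
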